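**Retrosynthetic overview**

1. Locants (azulene numbering of the core): C8a = quaternary ring-fusion carbon with CH3, C3a = ring-fusion CH, C3 = C(OH)(iPr), C4 = aroyloxy carbon, C6 = methyl-bearing alkene carbon, C8 = isovaleryloxy carbon; β = face of the C8a methyl.
2. Target 26 ⇒ bicyclic 4-ketone/8-enone 19 (ester cleavage, two acylations, two hydride additions from the β face); 19 ⇒ cycloadduct 17 by Saegusa–Ito oxidation.
3. 17 ⇒ open-chain 16 by an intramolecular (4+3) cascade that forms C3a–C8a (five-membered ring, first) and C5–C6 (seven-membered ring, second) in one operation.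
4. Enabling feature: in the seven-membered ring C3a–C4–C5–C6–C7–C8–C8a the tertiary 3-OH lies β to the C4 oxygen across C3a–H (an opened α,β-epoxy ketone, so C3a/C4/C5 can be an epoxy enolsilane), and the C8 oxygen sits next to quaternary C8a (so C6/C7/C8/C8a can be a 2-siloxydiene); C1–C2 of the five-membered ring is the tether.
5. 16 ⇒ epoxy diketone 15 ⇒ Z-trisubstituted (S)-allylic alcohol 10 (CBS reduction, then hydroxyl-directed epoxidation) ⇒ hex-5-ynoic acid, MeI, Ac2O, iPrZnBr and (E)-1-bromoprop-1-ene.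

Key step: step 10

Assumption: the stereocentre α to the amide/ketone carbonyl in 5–15 (the later C8a) is carried as a mixture of epimers, because step 9 converts it into an sp2 enol-ether carbon.

**Route**

Step 1
Reactants: 1 hex-5-ynoic acid
Product: 2 N-methoxy-N-methylhex-5-ynamide
Conditions: CDI, CH2Cl2, rt; then MeNHOMe·HCl, rt
Reagents that add atoms: N,O-dimethylhydroxylamine hydrochloride, CNOC.Cl
Why: Aminolysis of the acyl imidazolide (Weinreb amide synthesis) should be clean, the terminal alkyne being inert.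

Step 2
Reactants: 2 N-methoxy-N-methylhex-5-ynamide, 3 iodomethane, 4 acetic anhydride
Product: 6 N-methoxy-N,2-dimethyl-7-oxooct-5-ynamide, via lithium acetylide of the 2-methylated amide 5 (not isolated)
Conditions: LiN(iPr)2 (2.2 equiv), THF, −78 °C; MeI (1.0 equiv), −78 °C; then inverse addition to Ac2O (4 equiv), THF, −78 °C
Reagents that add atoms: iodomethane (3), CI; acetic anhydride (4), CC(=O)OC(C)=O
Why: The acetylide/amide-enolate dianion should be methylated only at the far more nucleophilic enolate carbon (enolate alkylation), and the surviving lithium acetylide is then acylated to the ynone (acetylide acylation); the new stereocentre is racemic and is erased in step 9.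

Step 3
Reactants: 6 N-methoxy-N,2-dimethyl-7-oxooct-5-ynamide
Product: 7 (5Z)-5-iodo-N-methoxy-N,2-dimethyl-7-oxooct-5-enamide
Conditions: NaI, AcOH, rt, dark
Reagents that add atoms: sodium iodide, [Na+].[I-]
Why: Conjugate hydroiodination of the ynone (iodide addition, anti protonation) should give the β-iodoenone with iodine cis to the acetyl group.

Step 4
Reactants: 7 (5Z)-5-iodo-N-methoxy-N,2-dimethyl-7-oxooct-5-enamide, 8 isopropylzinc bromide
Product: 9 (5Z)-N-methoxy-N,2-dimethyl-7-oxo-5-(propan-2-yl)oct-5-enamide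
Conditions: iPrZnBr, PdCl2(dppf) (5 mol%), THF, 0 °C to rt
Reagents that add atoms: isopropylzinc bromide (8), CC(C)[Zn]Br
Why: Negishi cross-coupling with retention of alkene geometry places the isopropyl group cis to the acetyl group; the wide-bite-angle dppf ligand should suppress β-hydride elimination, and the alkylzinc halide tolerates ketone and Weinreb amide.

Step 5
Reactants: 9 (5Z)-N-methoxy-N,2-dimethyl-7-oxo-5-(propan-2-yl)oct-5-enamide
Product: 10 (5Z,7S)-7-hydroxy-N-methoxy-N,2-dimethyl-5-(propan-2-yl)oct-5-enamide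
Conditions: (R)-2-methyl-CBS-oxazaborolidine (0.2 equiv), catecholborane, toluene, −78 °C
Reagents that add atoms: none
Why: In the Corey–Bakshi–Shibata reduction the alkenyl group acts as the large substituent, so the (R)-catalyst should give the (S)-allylic alcohol, the only source of absolute configuration in the route.

Step 6
Reactants: 10 (5Z,7S)-7-hydroxy-N-methoxy-N,2-dimethyl-5-(propan-2-yl)oct-5-enamide, 11 (E)-1-bromoprop-1-ene
Product: 13 (2E,8Z,10S)-10-hydroxy-5-methyl-8-(propan-2-yl)undeca-2,8-dien-4-one, via (E)-prop-1-enyllithium 12 (not isolated)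
Conditions: 11 (2.6 equiv), t-BuLi (5.2 equiv), Et2O, −78 °C; then 10, THF, −78 to 0 °C; 1 M HCl quench at −78 °C
Reagents that add atoms: (E)-1-bromoprop-1-ene (11), C/C=C/Br
Why: Bromine–lithium exchange with retention of geometry followed by Weinreb ketone synthesis (the first equivalent only deprotonates the alcohol, the chelated tetrahedral intermediate prevents over-addition) should give the (E)-enone.

Step 7
Reactants: 13 (2E,8Z,10S)-10-hydroxy-5-methyl-8-(propan-2-yl)undeca-2,8-dien-4-one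
Product: 14 (2E)-7-{(2S,3R)-3-[(1S)-1-hydroxyethyl]-2-(propan-2-yl)oxiran-2-yl}-5-methylhept-2-en-4-one
Conditions: mCPBA, NaHCO3, CH2Cl2, 0 °C
Reagents that add atoms: 3-chloroperoxybenzoic acid, OOC(=O)c1cccc(Cl)c1
Why: In this hydroxyl-directed (Henbest) epoxidation, allylic 1,3-strain with the cis isopropyl group holds the carbinol C–H in the alkene plane, so the peracid is delivered to the face of the OH and sets both epoxide carbons, while the electron-poor enone alkene is not attacked.

Step 8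
Reactants: 14 (2E)-7-{(2S,3R)-3-[(1S)-1-hydroxyethyl]-2-(propan-2-yl)oxiran-2-yl}-5-methylhept-2-en-4-one
Product: 15 (2E)-7-[(2S,3S)-3-acetyl-2-(propan-2-yl)oxiran-2-yl]-5-methylhept-2-en-4-one
Conditions: Dess–Martin periodinane, NaHCO3, CH2Cl2, rt
Reagents that add atoms: none
Why: Dess–Martin oxidation of the secondary alcohol should give the α,β-epoxy ketone under buffered conditions that leave the epoxide untouched.

Step 9
Reactants: 15 (2E)-7-[(2S,3S)-3-acetyl-2-(propan-2-yl)oxiran-2-yl]-5-methylhept-2-en-4-one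
Product: 16 triethyl({1-[(2S,3S)-3-{(5E)-3-methyl-4-[(triethylsilyl)oxy]hepta-3,5-dien-1-yl}-3-(propan-2-yl)oxiran-2-yl]ethenyl}oxy)silane (3-ene geometry mixed)
Conditions: LiN(iPr)2 (2.5 equiv), Et3SiCl (3 equiv), THF, −78 °C (in situ quench); Et3N, pentane, filtration
Reagents that add atoms: chlorotriethylsilane, CC[Si](Cl)(CC)CC
Why: Kinetic enolisation with in situ O-silylation should take the methyl ketone at CH3 (the epoxide C–H is not removed) and the enone at its α'-CH (the kinetic site of enones), giving the epoxy enolsilane and the 2-siloxydiene in one operation; the geometry of the tetrasubstituted enol ether is immaterial.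

Step 10
Reactants: 16 triethyl({1-[(2S,3S)-3-{(5E)-3-methyl-4-[(triethylsilyl)oxy]hepta-3,5-dien-1-yl}-3-(propan-2-yl)oxiran-2-yl]ethenyl}oxy)silane
Product: 17 (3S,3aR,8aR)-6,8a-dimethyl-3-(propan-2-yl)-3,8-bis[(triethylsilyl)oxy]-2,3,3a,5,6,8a-hexahydroazulen-4(1H)-one (cis-fused, C6 epimers)
Conditions: Et3SiOTf (0.2 equiv), CH2Cl2 (0.01 M), −78 °C; Et3N quench
Reagents that add atoms: none
Why: Proposed new method: Et3SiOTf silylates the epoxide oxygen, the C–O bond at the carbon next to the enol silane ionises towards a 2-siloxyallyl cation, the methyl-bearing enol-ether carbon of the tethered 2-siloxydiene attacks that carbon opposite the leaving oxygen, and the resulting silyloxy-stabilised allyl cation is captured at its propenyl terminus by the CH2 end of the enol silane, after which the silyl cation is passed on to the next epoxide; the closest known reaction type is the silyl-triflate-catalysed intramolecular (4+3) cycloaddition of epoxy enolsilanes with tethered furans and simple dienes, extended here to an acyclic 2-siloxydiene that forms a quaternary centre. The five-membered ring closes by endo-mode, SN2-like opening of the epoxide (C8a to C3a), and the seven-membered ring by 7-endo attack of the enol silane on the allyl cation (C5 to C6), the second bond of the formal (4+3) cycloaddition. C3 keeps the epoxide configuration, C3a is set by inversion at the epoxide CH (the cis acetyl/isopropyl geometry of 15 therefore puts the 3-oxygen cis to H-3a), C8a is set relative to C3a by compact stacking of the diene under the allyl unit, which brings the two oxygen-bearing carbons C4 and C8 to the same side and gives the cis ring fusion, and C6 forms as a mixture that step 11 erases. The step needs (a) attack through the enol-ether carbon only, secured by the siloxy group, which makes this carbon the one nucleophilic site of the diene and stabilises the cation formed, (b) 1,4- and not 1,2-capture of that cation, expected because 1,2-closure would join two contiguous fully substituted carbons in a reversible aldol-type step, and (c) cis over trans fusion, favoured because the extended arrangement would force the enol-ether methyl under the silyloxy group of the allyl unit. High dilution and low temperature should hold back intermolecular enol-silane/epoxide reactions and Lewis-acid rearrangement of the trisubstituted epoxide.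

Step 11
Reactants: 17 (3S,3aR,8aR)-6,8a-dimethyl-3-(propan-2-yl)-3,8-bis[(triethylsilyl)oxy]-2,3,3a,5,6,8a-hexahydroazulen-4(1H)-one
Product: 19 (3S,3aR,8aR)-3-hydroxy-6,8a-dimethyl-3-(propan-2-yl)-2,3,3a,5-tetrahydroazulene-4,8(1H,8aH)-dione, via triethylsilyl-protected enedione 18 (not isolated)
Conditions: Pd(OAc)2 (1.1 equiv), MeCN, rt; filtration; then HF·pyridine, THF, 0 °C
Reagents that add atoms: none
Why: Saegusa–Ito oxidation (oxa-π-allylpalladium from the enol silane, β-hydride elimination of H-6) should give the enone regiospecifically and erase C6, and fluoride then cleaves the tertiary silyl ether without base that could trigger retro-aldol cleavage.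

Step 12
Reactants: 19 (3S,3aR,8aR)-3-hydroxy-6,8a-dimethyl-3-(propan-2-yl)-2,3,3a,5-tetrahydroazulene-4,8(1H,8aH)-dione
Product: 20 (3S,3aS,4R,8aR)-3,4-dihydroxy-6,8a-dimethyl-3-(propan-2-yl)-2,3,3a,4,5,8a-hexahydroazulen-8(1H)-one
Conditions: Me4NBH(OAc)3, AcOH/MeCN, −30 °C
Reagents that add atoms: none
Why: In this Evans–Saksena directed reduction the 3-OH binds boron and delivers hydride to the 4-ketone on its own (β, convex) face, which sets C4 with the oxygen trans to the 3-OH, while the enone, lacking a suitably placed hydroxyl, should not be reduced by this mild reagent.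

Step 13
Reactants: 20 (3S,3aS,4R,8aR)-3,4-dihydroxy-6,8a-dimethyl-3-(propan-2-yl)-2,3,3a,4,5,8a-hexahydroazulen-8(1H)-one, 21 4-acetoxybenzoyl chloride
Product: 22 (3S,3aS,4R,8aR)-3-hydroxy-6,8a-dimethyl-8-oxo-3-(propan-2-yl)-1,2,3,3a,4,5,8,8a-octahydroazulen-4-yl 4-(acetyloxy)benzoate
Conditions: 21, Et3N, DMAP (cat.), CH2Cl2, 0 °C to rt
Reagents that add atoms: 4-acetoxybenzoyl chloride (21), CC(=O)Oc1ccc(cc1)C(Cl)=O
Why: DMAP-catalysed acylation should take the secondary alcohol and leave the hindered tertiary alcohol.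

Step 14
Reactants: 22 (3S,3aS,4R,8aR)-3-hydroxy-6,8a-dimethyl-8-oxo-3-(propan-2-yl)-1,2,3,3a,4,5,8,8a-octahydroazulen-4-yl 4-(acetyloxy)benzoate
Product: 23 (3S,3aS,4R,8S,8aR)-3,8-dihydroxy-6,8a-dimethyl-3-(propan-2-yl)-1,2,3,3a,4,5,8,8a-octahydroazulen-4-yl 4-(acetyloxy)benzoate
Conditions: NaBH4, CeCl3·7H2O, MeOH, −78 °C
Reagents that add atoms: none
Why: In this Luche 1,2-reduction hydride is expected from the convex β face of the cis-fused bicycle (the α face is screened by the folded five-membered ring and its isopropyl group), which sets C8 with the hydroxyl α.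

Step 15
Reactants: 23 (3S,3aS,4R,8S,8aR)-3,8-dihydroxy-6,8a-dimethyl-3-(propan-2-yl)-1,2,3,3a,4,5,8,8a-octahydroazulen-4-yl 4-(acetyloxy)benzoate, 24 3-methylbutanoyl chloride
Product: 25 (3S,3aS,4R,8S,8aR)-3-hydroxy-6,8a-dimethyl-8-[(3-methylbutanoyl)oxy]-3-(propan-2-yl)-1,2,3,3a,4,5,8,8a-octahydroazulen-4-yl 4-(acetyloxy)benzoate
Conditions: 24, pyridine, DMAP (cat.), CH2Cl2, 0 °C to rt
Reagents that add atoms: 3-methylbutanoyl chloride (24), CC(C)CC(Cl)=O
Why: Acylation of the secondary allylic alcohol with the acid chloride and DMAP should proceed while the tertiary alcohol stays free.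

Step 16
Reactants: 25 (3S,3aS,4R,8S,8aR)-3-hydroxy-6,8a-dimethyl-8-[(3-methylbutanoyl)oxy]-3-(propan-2-yl)-1,2,3,3a,4,5,8,8a-octahydroazulen-4-yl 4-(acetyloxy)benzoate
Product: 26 (3S,3aS,4R,8S,8aR)-3-hydroxy-6,8a-dimethyl-8-[(3-methylbutanoyl)oxy]-3-(propan-2-yl)-1,2,3,3a,4,5,8,8a-octahydroazulen-4-yl 4-hydroxybenzoate (CNP0086724.3)
Conditions: K2CO3 (0.2 equiv), MeOH, 0 °C
Reagents that add atoms: none
Why: Carbonate-catalysed methanolysis should cleave the aryl acetate far faster than the two secondary alkyl esters, and the phenoxide formed deactivates the benzoate towards further attack.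

**Compound list**

1 | hex-5-ynoic acid | C#CCCCC(=O)O | starting material
2 | N-methoxy-N-methylhex-5-ynamide | C#CCCCC(=O)N(C)OC | intermediate
3 | iodomethane | CI | starting material
4 | acetic anhydride | CC(=O)OC(C)=O | starting material
5 | lithium acetylide of N-methoxy-N,2-dimethylhex-5-ynamide (racemic at C2) | [Li]C#CCCC(C)C(=O)N(C)OC | intermediate
6 | N-methoxy-N,2-dimethyl-7-oxooct-5-ynamide (racemic at C2) | CC(=O)C#CCCC(C)C(=O)N(C)OC | intermediate
7 | (5Z)-5-iodo-N-methoxy-N,2-dimethyl-7-oxooct-5-enamide | CC(=O)/C=C(\I)CCC(C)C(=O)N(C)OC | intermediate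
8 | isopropylzinc bromide | CC(C)[Zn]Br | starting material
9 | (5Z)-N-methoxy-N,2-dimethyl-7-oxo-5-(propan-2-yl)oct-5-enamide | CC(=O)/C=C(\C(C)C)CCC(C)C(=O)N(C)OC | intermediate
10 | (5Z,7S)-7-hydroxy-N-methoxy-N,2-dimethyl-5-(propan-2-yl)oct-5-enamide | C[C@H](O)/C=C(\C(C)C)CCC(C)C(=O)N(C)OC | intermediate
11 | (E)-1-bromoprop-1-ene | C/C=C/Br | starting material
12 | (E)-prop-1-enyllithium | C/C=C/[Li] | intermediate
13 | (2E,8Z,10S)-10-hydroxy-5-methyl-8-(propan-2-yl)undeca-2,8-dien-4-one | C[C@H](O)/C=C(\C(C)C)CCC(C)C(=O)/C=C/C | intermediate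
14 | (2E)-7-{(2S,3R)-3-[(1S)-1-hydroxyethyl]-2-(propan-2-yl)oxiran-2-yl}-5-methylhept-2-en-4-one | C[C@H](O)[C@H]1O[C@]1(C(C)C)CCC(C)C(=O)/C=C/C | intermediate
15 | (2E)-7-[(2S,3S)-3-acetyl-2-(propan-2-yl)oxiran-2-yl]-5-methylhept-2-en-4-one | CC(=O)[C@H]1O[C@]1(C(C)C)CCC(C)C(=O)/C=C/C | intermediate
16 | triethyl({1-[(2S,3S)-3-{(5E)-3-methyl-4-[(triethylsilyl)oxy]hepta-3,5-dien-1-yl}-3-(propan-2-yl)oxiran-2-yl]ethenyl}oxy)silane (3-ene geometry mixed) | C=C(O[Si](CC)(CC)CC)[C@H]1O[C@]1(C(C)C)CCC(C)=C(O[Si](CC)(CC)CC)/C=C/C | intermediate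
17 | (3S,3aR,8aR)-6,8a-dimethyl-3-(propan-2-yl)-3,8-bis[(triethylsilyl)oxy]-2,3,3a,5,6,8a-hexahydroazulen-4(1H)-one (cis-fused, C6 epimers) | CC1C=C(O[Si](CC)(CC)CC)[C@]2(C)CC[C@](O[Si](CC)(CC)CC)(C(C)C)[C@@H]2C(=O)C1 | intermediate
18 | (3S,3aR,8aR)-6,8a-dimethyl-3-(propan-2-yl)-3-[(triethylsilyl)oxy]-2,3,3a,5-tetrahydroazulene-4,8(1H,8aH)-dione | CC1=CC(=O)[C@]2(C)CC[C@](O[Si](CC)(CC)CC)(C(C)C)[C@@H]2C(=O)C1 | intermediate
19 | (3S,3aR,8aR)-3-hydroxy-6,8a-dimethyl-3-(propan-2-yl)-2,3,3a,5-tetrahydroazulene-4,8(1H,8aH)-dione | CC1=CC(=O)[C@]2(C)CC[C@](O)(C(C)C)[C@@H]2C(=O)C1 | intermediate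
20 | (3S,3aS,4R,8aR)-3,4-dihydroxy-6,8a-dimethyl-3-(propan-2-yl)-2,3,3a,4,5,8a-hexahydroazulen-8(1H)-one | CC1=CC(=O)[C@]2(C)CC[C@](O)(C(C)C)[C@@H]2[C@H](O)C1 | intermediate
21 | 4-acetoxybenzoyl chloride | CC(=O)Oc1ccc(cc1)C(Cl)=O | starting material
22 | (3S,3aS,4R,8aR)-3-hydroxy-6,8a-dimethyl-8-oxo-3-(propan-2-yl)-1,2,3,3a,4,5,8,8a-octahydroazulen-4-yl 4-(acetyloxy)benzoate | CC1=CC(=O)[C@]2(C)CC[C@](O)(C(C)C)[C@@H]2[C@H](OC(=O)c2ccc(OC(C)=O)cc2)C1 | intermediate
23 | (3S,3aS,4R,8S,8aR)-3,8-dihydroxy-6,8a-dimethyl-3-(propan-2-yl)-1,2,3,3a,4,5,8,8a-octahydroazulen-4-yl 4-(acetyloxy)benzoate | CC1=C[C@H](O)[C@]2(C)CC[C@](O)(C(C)C)[C@@H]2[C@H](OC(=O)c2ccc(OC(C)=O)cc2)C1 | intermediate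
24 | 3-methylbutanoyl chloride | CC(C)CC(Cl)=O | starting material
25 | (3S,3aS,4R,8S,8aR)-3-hydroxy-6,8a-dimethyl-8-[(3-methylbutanoyl)oxy]-3-(propan-2-yl)-1,2,3,3a,4,5,8,8a-octahydroazulen-4-yl 4-(acetyloxy)benzoate | CC1=C[C@H](OC(=O)CC(C)C)[C@]2(C)CC[C@](O)(C(C)C)[C@@H]2[C@H](OC(=O)c2ccc(OC(C)=O)cc2)C1 | intermediate
26 | (3S,3aS,4R,8S,8aR)-3-hydroxy-6,8a-dimethyl-8-[(3-methylbutanoyl)oxy]-3-(propan-2-yl)-1,2,3,3a,4,5,8,8a-octahydroazulen-4-yl 4-hydroxybenzoate | CC1=C[C@H](OC(=O)CC(C)C)[C@]2(C)CC[C@](O)(C(C)C)[C@@H]2[C@H](OC(=O)c2ccc(O)cc2)C1 | target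

**Step count and risks**

Total step count: 16. Longest linear sequence: 16 steps (from hex-5-ynoic acid).

Steps most likely to fail:

Step 10 (proposed new method). What may go wrong: the wrong facial pairing in the first C–C bond formation (trans ring fusion), closure of the intermediate cation at the carbonyl carbon instead of the propenyl terminus, or Lewis-acid rearrangement of the epoxide before it is captured. The fallback uses known chemistry: a plain 1,3-diene as the four-carbon partner, as in the precedented intramolecular epoxy enolsilane (4+3) cycloadditions, with the C8 oxygen introduced afterwards. It sets out from (E)-1-bromoprop-1-ene (11) and comes back to the route at 18. Zr-catalysed carboalumination of commercial pent-4-yn-1-ol (Me3Al, Cp2ZrCl2) and coupling of the alkenylalane with 11 (Pd(PPh3)4, ZnCl2) should give (4E,6E)-4-methylocta-4,6-dien-1-ol F1, with the methyl cis to the propenyl group. Dess–Martin oxidation gives (4E,6E)-4-methylocta-4,6-dienal F2, Ohira–Bestmann homologation (K2CO3, MeOH) gives (5E,7E)-5-methylnona-5,7-dien-1-yne F3, and n-BuLi followed by Ac2O gives (7E,9E)-7-methylundeca-7,9-dien-3-yn-2-one F4. The conditions of steps 3, 4 and 5 then give (3Z,7E,9E)-4-iodo-7-methylundeca-3,7,9-trien-2-one F5, (3Z,7E,9E)-7-methyl-4-(propan-2-yl)undeca-3,7,9-trien-2-one F6 and (2S,3Z,7E,9E)-7-methyl-4-(propan-2-yl)undeca-3,7,9-trien-2-ol F7. Ti(OiPr)4/t-BuOOH (hydroxyl-directed, diene untouched) gives (1S)-1-[(2R,3S)-3-[(3E,5E)-3-methylhepta-3,5-dien-1-yl]-3-(propan-2-yl)oxiran-2-yl]ethan-1-ol F8, Dess–Martin oxidation gives 1-[(2S,3S)-3-[(3E,5E)-3-methylhepta-3,5-dien-1-yl]-3-(propan-2-yl)oxiran-2-yl]ethan-1-one F9, and LiN(iPr)2/Et3SiCl gives triethyl({1-[(2S,3S)-3-[(3E,5E)-3-methylhepta-3,5-dien-1-yl]-3-(propan-2-yl)oxiran-2-yl]ethenyl}oxy)silane F10. Et3SiOTf (catalytic, CH2Cl2, −78 °C) should convert F10 into (3S,3aR,8aS)-6,8a-dimethyl-3-(propan-2-yl)-3-[(triethylsilyl)oxy]-2,3,3a,5,6,8a-hexahydroazulen-4(1H)-one F11 (6-H cis to the 8a-methyl); the methyl placed inside on the diene terminus again disfavours the extended transition state. Photooxygenation (O2, light, tetraphenylporphyrin; Schenck ene reaction, H-6 being the only allylic hydrogen) gives (3S,3aR,8aR)-8-hydroperoxy-6,8a-dimethyl-3-(propan-2-yl)-3-[(triethylsilyl)oxy]-2,3,3a,5,8,8a-hexahydroazulen-4(1H)-one F12, and Ac2O/pyridine/DMAP (Kornblum–DeLaMare dehydration) converts it into 18, from where step 11 continues with the HF·pyridine treatment.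

Step 14. What may go wrong: poor or reversed facial selectivity of hydride delivery to the C8 carbonyl, which is flanked by the quaternary carbon. The fallback sets out from 22 and comes back at 25. If hydride is delivered mainly from the α face, the reduction gives (3S,3aS,4R,8R,8aR)-3,8-dihydroxy-6,8a-dimethyl-3-(propan-2-yl)-1,2,3,3a,4,5,8,8a-octahydroazulen-4-yl 4-(acetyloxy)benzoate F13. Mitsunobu esterification of this alcohol with 3-methylbutanoic acid (PPh3, diisopropyl azodicarboxylate, toluene) installs the isovalerate with inversion and gives 25 directly, so step 15 is not needed.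

Step 4. What may go wrong: β-hydride elimination and re-insertion on palladium (isomerisation or loss of the secondary alkyl group) or scrambling of the alkene geometry during coupling. The fallback sets out from 7 and comes back at 9. Suzuki–Miyaura coupling of 7 with isopropenylboronic acid pinacol ester (Pd(PPh3)4, K3PO4, THF/H2O) is an sp2–sp2 coupling with retention and no β-hydrogen problem, and should give (5Z)-N-methoxy-N,2-dimethyl-7-oxo-5-(prop-1-en-2-yl)oct-5-enamide F14. Hydrogenation with RhCl(PPh3)3 (H2, benzene) should then saturate only the unhindered 1,1-disubstituted alkene and give 9.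

**Further compounds**

F1 | step 10 | (4E,6E)-4-methylocta-4,6-dien-1-ol | OCCC/C(C)=C/C=C/C
F2 | step 10 | (4E,6E)-4-methylocta-4,6-dienal | O=CCC/C(C)=C/C=C/C
F3 | step 10 | (5E,7E)-5-methylnona-5,7-dien-1-yne | C#CCC/C(C)=C/C=C/C
F4 | step 10 | (7E,9E)-7-methylundeca-7,9-dien-3-yn-2-one | CC(=O)C#CCC/C(C)=C/C=C/C
F5 | step 10 | (3Z,7E,9E)-4-iodo-7-methylundeca-3,7,9-trien-2-one | CC(=O)/C=C(\I)CC/C(C)=C/C=C/C
F6 | step 10 | (3Z,7E,9E)-7-methyl-4-(propan-2-yl)undeca-3,7,9-trien-2-one | CC(=O)/C=C(\C(C)C)CC/C(C)=C/C=C/C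
F7 | step 10 | (2S,3Z,7E,9E)-7-methyl-4-(propan-2-yl)undeca-3,7,9-trien-2-ol | C[C@H](O)/C=C(\C(C)C)CC/C(C)=C/C=C/C
F8 | step 10 | (1S)-1-[(2R,3S)-3-[(3E,5E)-3-methylhepta-3,5-dien-1-yl]-3-(propan-2-yl)oxiran-2-yl]ethan-1-ol | C[C@H](O)[C@H]1O[C@]1(C(C)C)CC/C(C)=C/C=C/C
F9 | step 10 | 1-[(2S,3S)-3-[(3E,5E)-3-methylhepta-3,5-dien-1-yl]-3-(propan-2-yl)oxiran-2-yl]ethan-1-one | CC(=O)[C@H]1O[C@]1(C(C)C)CC/C(C)=C/C=C/C
F10 | step 10 | triethyl({1-[(2S,3S)-3-[(3E,5E)-3-methylhepta-3,5-dien-1-yl]-3-(propan-2-yl)oxiran-2-yl]ethenyl}oxy)silane | C=C(O[Si](CC)(CC)CC)[C@H]1O[C@]1(C(C)C)CC/C(C)=C/C=C/C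
F11 | step 10 | (3S,3aR,8aS)-6,8a-dimethyl-3-(propan-2-yl)-3-[(triethylsilyl)oxy]-2,3,3a,5,6,8a-hexahydroazulen-4(1H)-one (6-H cis to 8a-methyl) | C[C@@H]1C=C[C@]2(C)CC[C@](O[Si](CC)(CC)CC)(C(C)C)[C@@H]2C(=O)C1
F12 | step 10 | (3S,3aR,8aR)-8-hydroperoxy-6,8a-dimethyl-3-(propan-2-yl)-3-[(triethylsilyl)oxy]-2,3,3a,5,8,8a-hexahydroazulen-4(1H)-one (8-OOH cis to 8a-methyl) | CC1=C[C@@H](OO)[C@]2(C)CC[C@](O[Si](CC)(CC)CC)(C(C)C)[C@@H]2C(=O)C1
F13 | step 14 | (3S,3aS,4R,8R,8aR)-3,8-dihydroxy-6,8a-dimethyl-3-(propan-2-yl)-1,2,3,3a,4,5,8,8a-octahydroazulen-4-yl 4-(acetyloxy)benzoate | CC1=C[C@@H](O)[C@]2(C)CC[C@](O)(C(C)C)[C@@H]2[C@H](OC(=O)c2ccc(OC(C)=O)cc2)C1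
F14 | step 4 | (5Z)-N-methoxy-N,2-dimethyl-7-oxo-5-(prop-1-en-2-yl)oct-5-enamide | CC(=O)/C=C(\C(C)=C)CCC(C)C(=O)N(C)OC
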